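Time comes first in this note to whoever takes over the bench: the flask is counted in half-lives of target.

- south: starting material 0.050 M; partner 0.55 equiv; run made earlier
- flask: starting material 0.050 M; partner 1.10 equiv; time 5.0 d

south run (percent of the starting material charged)

| time / h | target / % | starting material / % |
|---|---|---|
| 3.00 | 14.1 | 3.8 |
| 6.00 | 10.1 | 2.0 |
| 10.0 | 5.4 | 2.2 |
| 15.0 | 2.0 | 1.0 |
| 20.0 | 1.2 | 1.5 |
| 25.0 | 1.3 | 0.7 |

(readings scatter by 0.3 percentage points)

- what was read earlier has a scatter of 0.3 percentage points, one standard deviation

1. time, not beyond 5.0 d, at which the flask holds most target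
2. the amount of target, in percent of the starting material charged, at that time

- South's target falls from 14.1% at 3.00 h to 2.0% at 15.0 h, so I read its half-life, the time in which a falling [target] halves, as 4.26 h. I assume it holds in the flask, which has twice south's partner.
- South's readings start at 3.00 h with target at its highest reading, 14.1%, so they show no rise and I can't read a peak time from them.
- Don't leave the flask standing for target: the 5.0 d allowed is 28.2 half-lives, so I expect hardly any of the peak amount at the end.
- The forecast gives 23% at 0.075 d, and says “After that, target only falls”.
- The flask peaks at 25.6% at 0.120 d.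

    partner → second intermediate (k = 4.80 × 10⁻⁴ s⁻¹)
    starting material ⇌ open intermediate (K = 10.0, k = 6.00 × 10⁻⁴ s⁻¹)
    second intermediate → side product (k = 1.40 × 10⁻⁴ s⁻¹)
    2 open intermediate → homo product (k = 0.00190 M⁻¹ s⁻¹)
    open intermediate + second intermediate ⇌ target (K = 65.0 M⁻¹, k = 0.00360 M⁻¹ s⁻¹)

- From that peak to 0.500 d is 2.14 half-lives, which gives 5.81%; the flask holds 8.20%, which is more. The same flask left until 3.0 d reaches 25.6% on the way, and 16.2 half-lives after the peak time the count leaves <0.001%. That flask ends with 0% target and homo product at 97.1% of the starting material charged.

All runs stem from a simulated flask for an exercise; noise was put on by code.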